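The left-handed product was what I set out to count, in a flask charged with a racemate whose hands are taken by a single-handed coupling partner that dissolves from a held gas.

left-handed substrate 1.0 mM; gas 0.40 mM (held); right-handed substrate 1.0 mM; time 40 min

    coupling partner + right-handed substrate → right-handed product (k1 = 27.9 /M/s)
    gas ⇌ coupling partner, rate k2*(csat - [coupling partner]) (k2 = 0.126 /s, csat = 0.40 mM)
    left-handed substrate ⇌ right-handed substrate (k3 = 2.08 /s)
    coupling partner + left-handed substrate → left-handed product (k4 = 84.6 /M/s)

- coupling partner is single-handed; left-handed substrate and right-handed substrate are mirror images of each other, charged as a racemate, each of them at the stated concentration
- at the start none of coupling partner is dissolved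
- the reaction counts as stopped when no species that holds the left-handed substrate and right-handed substrate together changes by six tenths of a point or more over the second half of the time
- run time (flask): 40 min
- the handed part of coupling partner does not stay in what it makes, so the products of the two hands are mirror images too

* which holds at 40 min: what has brought the reaction to rest, or that it has not come to rest (forward and back rates have come level / it is still moving / all of the left-handed substrate has reacted)
* left-handed product at 40 min, in percent of the left-handed substrate and right-handed substrate together charged
* right-handed product at 40 min, in percent of the left-handed substrate and right-handed substrate together charged

One thing looked wrong at first. The left-handed substrate was half of the charge, yet I expected 75.2% of the charge to end as left-handed product.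

The reckoning cleared this up. I took [coupling partner] at its ceiling of 0.40 mM, so the faster coupling ran at 0.0338 /s against 2.08 /s for the turning of one hand into the other. The turning was faster than this coupling by 1.79 powers of ten, so I reckoned that the left-handed substrate would be refilled from the right-handed as it was used. I therefore took the two hands to stay nearly equal and the products to split by the selectivity factor of 3.03. An equal pool falls with the mean of the two coupling constants, and dividing that by the logarithm of ten gave the quantity I carried, the decade rate: the powers of ten of substrate lost per minute at full [coupling partner], here 0.586 /min. Over 40 min that allowed 23.4 powers of ten.

The forecast gave 75.1% and 24.9%, with the end all of the left-handed substrate has reacted. My share was 75.2%, and the forecast's ground for its own figure was that "the faster-reacting left hand runs a touch low".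

The simulation gave 75.1% and 24.9%, with the end all of the left-handed substrate has reacted.

Between 2.00 min and 4.00 min, the left-handed substrate in this flask fell from 8.24% to 0.652%, a reading of 0.551 /min, a little less than the decade rate. From 4.00 min to 15 min, the decade rate gave 6.45 further powers of ten, and the same flask read at 15 min showed 0% left-handed substrate and 75.1% left-handed product. So the flask had come to rest. At 400 min, the right-handed product stood at 24.9%, a change of 0 percentage points.

(The numbers were chosen freely; no experiment stands behind them.)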